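The readings were generated by integration with constants of no real substance; noise was put on by code.

Put the charge into one flask, and the first question is which.

all flasks: substrate 0.10 M; gas 7.7 mM (held)

|  | free catalyst | temperature | remark | time |
|---|---|---|---|---|
| red | 1 mM | 6 °C | run made earlier |  |
| ochre | 4 mM | 20 °C | run made earlier |  |
| south | 2.0 mM | 0 °C |  | 30 h |
| west | 2.0 mM |  | at 0 °C until 10 h, from then on at 25 °C | 30 h |
| south-west | 2.0 mM | 25 °C |  | 30 h |

- red (time / h: product / %, substrate / %): 5.00: 2, 96; 12.0: 8, 94; 25.0: 16, 80; 40.0: 24, 75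
- ochre (time / h: product / %, substrate / %): 2.00: 16, 83; 4.00: 30, 67; 10.0: 68, 33; 15.0: 83, 19

(each reading ± 1.5 percentage points)

- at the start none of the gas is in solution

1. which flask leads in amount of product, in percent of the substrate charged ("all alike" within 1.5 percentage points) (south / west / south-west / all alike)
2. how much product is there at the end, in percent of the substrate charged: south
3. how much product is there at the end, in percent of the substrate charged: west
4. how much product is there at the end, in percent of the substrate charged: south-west

Does the substrate go anywhere but to product? Not visibly: in the ochre run at 10.0 h the two add to 101%.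

What law? Pseudo-first-order in my reckoning: the fraction of substrate left is exp(−kt), with k the flask's rate constant. Taking k proportional to free catalyst and scaling to 2.0 mM, the last red reading gives 0.0137 h⁻¹ at 6 °C, and the ochre reading at 10.0 h gives 0.0570 h⁻¹ at 20 °C.

And at the asked temperatures? Stretching that factor of 4.16 geometrically gives 0.00746 h⁻¹ at 0 °C and 0.0947 h⁻¹ at 25 °C.

How do you treat west, with its change of temperature? As a large term plus a correction. The cold hours add 0.0746 and the warm hours add 1.89, so the cold term is small. Their sum, 1.97, is the exposure E: k times hours, added over a flask's stages, with exp(−E) the substrate left.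

Your three answers? South has E = 0.224, so 20.0% product. West reaches 86.0%. South-west has E = 2.84, so 94.2%, and it leads.

Where is this weakest? Red and ochre changed catalyst and temperature together, so the proportionality is my assumption, untested by them. Ochre's k also climbs, from 0.0892 h⁻¹ at 4.00 h to 0.114 h⁻¹ at 10.0 h, and my E carries no such lag.

The forecast names south-west, with 19% (12% to 27%) for south, 83% (70% to 91%) for west and 92% (82% to 97%) for south-west, lower than mine on the two warmed flasks, and it goes to the asked temperatures by its own step: “a factor of about 4 over 14 °C, so Ea ≈ 67 kJ/mol”.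

The simulation puts south-west in the lead: south 20.8%, west 84.4%, south-west 93.9%.

    partner + free catalyst ⇌ catalyst intermediate A (K = 140 M⁻¹, k = 0.0890 M⁻¹ s⁻¹, Ea = 53.0 kJ mol⁻¹, ΔH = −34.0 kJ mol⁻¹)
    catalyst intermediate A → catalyst intermediate B (k = 0.0460 s⁻¹, Ea = 80.0 kJ mol⁻¹)
    substrate + catalyst intermediate B ⇌ catalyst intermediate C (K = 360 M⁻¹, k = 0.00230 M⁻¹ s⁻¹, Ea = 52.0 kJ mol⁻¹, ΔH = −4.00 kJ mol⁻¹)
    catalyst intermediate C ⇌ catalyst intermediate D (K = 4.20, k = 0.0360 s⁻¹, Ea = 76.0 kJ mol⁻¹, ΔH = 35.0 kJ mol⁻¹)
    catalyst intermediate D → released group + catalyst intermediate E (k = 6.90 × 10⁻⁴ s⁻¹, Ea = 81.0 kJ mol⁻¹)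
    catalyst intermediate E → free catalyst + product (k = 5.60 × 10⁻⁴ s⁻¹, Ea = 87.0 kJ mol⁻¹)
    gas ⇌ partner, rate k7*(csat - [partner]) (kL = 0.00170 s⁻¹)
    (constants at 0 °C)

West's 84.4% reads back as E = 1.86, below my 1.97. Its 6.66% of product at 10.0 h, the change of temperature, reads back as 0.0689, against my cold term of 0.0746. The neighbouring flask is west with 3.40 mM of free catalyst. Scaling E with the catalyst gives 3.35, so 96.5% product. That flask gives 96.8% product, with 3.22% of the substrate left.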